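(The numbers are those of an exercise, and the outcome is calculated.)

Amounts first: each set-up gets 20 mM of substrate, the closed flask teal in one charge, the flow tank ochre as a steady feed.

- teal: substrate 20 mM; time 10 min; a closed flask charged with all of it at once and left for 10 min
- ochre: substrate 20 mM; one stirred flow tank at steady state, fed with the mixture as stated, mean residence time 10 min

* the set-up with the highest share of target in all that became target or side product, at the outlet or at the end ("none" if the first two lie within 2 percentage points) (teal / ochre / none)
* share of target in all that became target or side product, at the outlet or at the end, teal
* share of target in all that became target or side product, at the outlet or at the end, ochre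

- a species is counted by the substrate in it: one side product counts as two
- the stated concentrations are those of everything mixed, before any reaction; amounts are the same in each set-up
- run time (teal): 10 min

    substrate → intermediate C (k1 = 0.0059 s⁻¹)
    intermediate A ⇌ intermediate D (K2 = 0.99, k2 = 0.017 s⁻¹)
    intermediate B → target (k3 = 0.0033 s⁻¹)
    substrate → intermediate B (k4 = 0.0075 s⁻¹)
    intermediate D ⇌ intermediate E (K5 = 1.9, k5 = 0.0087 s⁻¹)
    intermediate C → target (k6 = 0.0039 s⁻¹)
    substrate ⇌ intermediate A (K7 = 5.0, k7 = 0.047 s⁻¹)
    substrate + target → side product (k8 = 0.60 L mol⁻¹ s⁻¹)

Substrate passes reversibly into intermediate A, then on to D and E, and leaks through intermediates B and C to target. Substrate meeting target gives side product.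

Two of us argued over this. My colleague watched the peak: teal starts at 20 mM, so target there is lost at 0.720 min⁻¹ per unit of target, and teal must come off worse.

I watched the mean. Walking the tank's steady balances back from intermediate E, and leaving out what the side step takes, puts c(intermediate E) at 1.39 times c(intermediate D), c(intermediate D) at 0.803 times c(intermediate A), and c(intermediate A) at 3.29 times c(substrate). With the drains to intermediates B and C, that gives c(substrate) = 1.07 mM in ochre. In teal, counting the drains on substrate, the pool of substrate, A, D and E holds 25.9 times c(substrate). Drained at that pace, its mid-run value is 0.662 mM.

So teal has N = 0.238: the loss number, the pseudo-first-order constant of target's loss at mean c(substrate), times the time. Ochre has N = 0.386.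

Each loss counts two. In the tank target stands at its outlet value throughout, so the share is 1/(1+2N), which gives 56.4%. In teal target rises from nothing, its mean about half its end value, so the share is 1/(1+N), which gives 80.8%. My pick is teal.

The forecast takes my side on the order, with teal best, but its numbers are its own: 78% (73% to 82%) for teal and 58.4% (56% to 61%) for ochre. Its ground is that the batch “starts with almost no target while substrate is highest”.

The simulation gives teal, with 83.4% for teal and 58.3% for ochre. The forecast's order and ochre hold, while its teal is 5.4 percentage points low. My colleague's peak figure fits the first moments, when teal's substrate stands above the tank's. Read at 4.00 min, teal's substrate is down to 0.585 mM.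

Read at 5.00 min, teal's substrate stands at 0.501 mM, less than the tank's reckoned 1.07 mM. On that reading N is 0.180 against my reckoned 0.238, so the mean-for-curve swap gives 84.7% against teal's 83.4%, an error of 1.3 points.

For teal read at 4.0 min, the reckoned mid-run substrate is 0.726 mM, so N is 0.105 and the share 90.5%. The computed share is 88.8%.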